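Readings and results are calculated from invented constants, and the scatter is random.

- Read the charges and the runs through the fraction of substrate left, not the fraction made.

| flask | substrate | gas phase | protic impurity | remark | time |
|---|---|---|---|---|---|
| noon | 10 mM | 1 mM (held) | 4 mM | run made earlier |  |
| spring | 15 mM | 1 mM (held) | 4 mM | run made earlier |  |
| winter | 20 mM | 1 mM (held) | 2 mM | run made earlier |  |
| epsilon | 20 mM | 1.0 mM (held) | 4.00 mM |  | 6.0 h |
| theta | 20 mM | 1.0 mM (held) | 4.00 mM |  | 8.0 h |
| alpha | 20 mM | 1.0 mM (held) | 4.00 mM |  | 5.0 h |

| run | time / h | target / % | over-reacted product / % | isomer of the product / % | substrate / % |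
|---|---|---|---|---|---|
| noon | 0.417 | 2 | 0 | 0 | 95 |
| noon | 0.667 | 3 | 0 | 2 | 92 |
| noon | 1.00 | 6 | 0 | 5 | 84 |
| noon | 2.00 | 10 | 1 | 11 | 73 |
| noon | 3.00 | 12 | 2 | 16 | 60 |
| noon | 5.00 | 9 | 6 | 30 | 42 |
| spring | 0.333 | 4 | 0 | 0 | 95 |
| spring | 1.00 | 6 | 0 | 5 | 86 |
| spring | 2.00 | 8 | 2 | 9 | 74 |
| spring | 2.50 | 10 | 3 | 10 | 70 |
| spring | 4.00 | 10 | 6 | 22 | 53 |
| spring | 5.00 | 9 | 3 | 25 | 44 |
| winter | 0.417 | 2 | 1 | 0 | 97 |
| winter | 1.33 | 7 | 1 | 5 | 81 |
| winter | 2.50 | 6 | 0 | 8 | 65 |
| winter | 4.00 | 7 | 3 | 18 | 53 |
| winter | 5.00 | 9 | 0 | 24 | 43 |

(standard deviation of a reading: 1.5 percentage points)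

- percent here means substrate units held: one homo dimer counts as two
- at the start none of the gas is dissolved
- steps that have been proposed: dissolved gas + target -> over-reacted product; dissolved gas + protic impurity -> quenched reagent; target <-> isomer of the product; gas phase <-> dissolved gas; 2 substrate -> homo dimer; substrate + dissolved gas -> target

- which of these there is most of at the end, counted by the substrate in it, epsilon (over-reacted product / target / isomer of the product / substrate)
- which of these there is most of at the end, counted by the substrate in it, theta (over-reacted product / target / isomer of the product / substrate)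
- which of these there is most of at the end, counted by the substrate in it, alpha (over-reacted product / target / isomer of the product / substrate)
- amount of the one of these that there is most of at the end, in percent of the substrate charged, epsilon
- amount of the one of these that there is most of at the end, in percent of the substrate charged, theta
- amount of the one of these that there is most of at the end, in percent of the substrate charged, alpha

- In the winter run, 65% left at 2.50 h gives 0.172 h⁻¹ as the loss constant, the natural logarithm of c(substrate) charged over c(substrate) left, divided by the time; this is an apparent first-order constant.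
- The noon run, at half the substrate and twice the protic impurity, gives 0.174 h⁻¹ from 42% left at 5.00 h; a different flask and a different time give nearly the same constant, so it is trusted.
- A straight line through the same winter reading parts from the constant: at 5.00 h the line leaves 30.0% and the constant 42.3%. The winter run read 43%, with a scatter of 1.5 percentage points, so the line is the one that cheats.
- The constant, as a reckoning separate from the forecast, leaves 42.3% of the substrate in alpha, 35.6% in epsilon and 25.2% in theta. It says nothing of the isomer of the product.
- The forecast gives substrate at 38% (34% to 42%) in epsilon, isomer of the product at 33% (28% to 38%) in theta and substrate at 45% (41% to 49%) in alpha. Its substrate figure for alpha stands above the reckoning. Of theta it says “so the isomer has probably overtaken, though this is a close call”.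
- The flask gives substrate at 37.8% in epsilon, isomer of the product at 33.8% in theta and substrate at 44.5% in alpha, so the forecast's marks held and each amount lies inside its range.

    dissolved gas + target → over-reacted product (k = 0.0780 M⁻¹ s⁻¹)
    dissolved gas + protic impurity → quenched reagent (k = 0.0440 M⁻¹ s⁻¹)
    target ⇌ isomer of the product (K = 7.20, k = 2.60 × 10⁻⁴ s⁻¹)
    gas phase ⇌ dissolved gas, rate k4*(csat - [dissolved gas]) (kL = 8.40 × 10⁻⁴ s⁻¹)
    2 substrate → homo dimer (k = 5.90 × 10⁻⁴ M⁻¹ s⁻¹)
    substrate + dissolved gas → target (k = 0.0730 M⁻¹ s⁻¹)

- Substrate in theta ends at 26.9%, a loss constant of 0.164 h⁻¹ against the 0.172 h⁻¹ carried forward, and it trails the isomer of the product by 6.9 points. The difference in time is the main reason for the gap in substrate between theta and alpha: theta taken back to the time of alpha holds 44.5% of substrate instead of 26.9%.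
- In the neighbour flask with 50 mM of substrate, the constant again leaves 35.6% at 6.00 h. The computed neighbour flask holds 31.8% of its substrate, with 45.9% as homo dimer against 22.5% in epsilon.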